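**Retrosynthetic overview**

1. Germacrane numbering is used (ring C1–C10; lactone O on C6, C11, C12; methylene C13; ester C14; hydroxymethyl C15). The endgame releases the C11=C13 methylene from a Mannich base after O8 angeloylation and O9 acetylation.
2. Key disconnection: the C8–C9 bond of the ten-membered ring, opened to a dialdehyde (C8 formyl on the γ-lactone, C9 formyl of a 2-formyl enoate C1=C10–C14). It is closed by a reductive γ-siloxyallylation with CrCl2/Et3SiCl that should form the ring, C8, C9, the C1=C10 geometry and the O8/O9 differentiation in one operation.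
3. Enabling feature: C9 is both a carbinol carbon of the C8/C9 diol and the allylic carbon on C10, the α-carbon of the C1=C10 enoate. The array C8(O)–C9(O)–C10(CO2Me)=C1 inside the ten-membered ring is therefore the retron of an enal-plus-aldehyde union, and both ring alkenes are cis within the ring, which eases medium-ring closure.
4. The dialdehyde comes from cross-metathesis (C1=C10, methyl 2-(hydroxymethyl)acrylate) on a trans-γ-lactone. Its C6/C7 centres are set in one auxiliary-controlled Evans syn-aldol of a succinate imide with a geometrically defined enal, and C8 and C9 are then relayed from C7.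
5. The enal is made from but-2-yne-1,4-diol (trans-hydroalumination/iodination, Negishi coupling). Ring order: γ-lactone (step 6), then the ten-membered carbocycle (step 13).

Key step: step 13

Remark: α/β descriptors refer to the usual germacranolide drawing (H-7α); all macrocycles are 1(10)E,4E, i.e. both ring alkenes are cis within the ring. It is assumed that Et3SiCl in step 13 silylates only the enal-derived oxygen.

**Route**

Step 1
Reactants: 1 but-2-yne-1,4-diol
Product: 2 4-[(tert-butyldiphenylsilyl)oxy]but-2-yn-1-ol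
Conditions: NaH (1.0 equiv), THF, 0 → 25 °C; then TBDPSCl (1.0 equiv)
Reagents that add atoms: tert-butylchlorodiphenylsilane CC(C)(C)[Si](Cl)(c1ccccc1)c1ccccc1
Why: The sparingly soluble monosodium alkoxide of the symmetrical diol should be O-silylated once, giving the mono-protected diol.

Step 2
Reactants: 2 4-[(tert-butyldiphenylsilyl)oxy]but-2-yn-1-ol
Product: 3 (2Z)-4-[(tert-butyldiphenylsilyl)oxy]-3-iodobut-2-en-1-ol
Conditions: NaAlH2(OCH2CH2OMe)2 (1.5 equiv), THF, 0 °C; then I2, −78 → 0 °C
Reagents that add atoms: iodine II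
Why: Alkoxide-directed trans-hydroalumination of the propargylic alcohol places aluminium on the distal alkyne carbon cis to the carbinol, and iodinolysis with retention should give the Z-iodoalkene that fixes the C4=C5 geometry (C6 and C15 trans).

Step 3
Reactants: 3 (2Z)-4-[(tert-butyldiphenylsilyl)oxy]-3-iodobut-2-en-1-ol; 4 but-3-en-1-ylzinc bromide
Product: 5 (2E)-3-{[(tert-butyldiphenylsilyl)oxy]methyl}hepta-2,6-dien-1-ol
Conditions: 4 (2.0 equiv), PdCl2(dppf) (5 mol %), THF, 25 → 50 °C
Reagents that add atoms: none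
Why: Negishi sp3–sp2 cross-coupling proceeds with retention of alkene geometry, so the C3 chain ends up cis to C6; the alkylzinc halide tolerates the free hydroxyl and the dppf ligand suppresses β-hydride elimination.

Step 4
Reactants: 5 (2E)-3-{[(tert-butyldiphenylsilyl)oxy]methyl}hepta-2,6-dien-1-ol
Product: 6 (2E)-3-{[(tert-butyldiphenylsilyl)oxy]methyl}hepta-2,6-dienal
Conditions: MnO2 (20 equiv), CH2Cl2, 25 °C
Reagents that add atoms: none
Why: Chemoselective allylic oxidation with MnO2 should give the enal without scrambling the trisubstituted alkene.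

Step 5
Reactants: 7 (4S)-4-benzyl-1,3-oxazolidin-2-one; 8 methyl 4-chloro-4-oxobutanoate
Product: 9 methyl 4-[(4S)-4-benzyl-2-oxo-1,3-oxazolidin-3-yl]-4-oxobutanoate
Conditions: n-BuLi, THF, −78 °C; then 8, −78 → 0 °C
Reagents that add atoms: none
Why: Standard N-acylation of the lithiated oxazolidinone by the acid chloride; the methyl ester is untouched at low temperature.

Step 6
Reactants: 9 methyl 4-[(4S)-4-benzyl-2-oxo-1,3-oxazolidin-3-yl]-4-oxobutanoate; 6 (2E)-3-{[(tert-butyldiphenylsilyl)oxy]methyl}hepta-2,6-dienal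
Product: 11 trans-γ-lactone imide (4S)-4-benzyl-3-{[(2R,3S)-2-[(1E)-2-{[(tert-butyldiphenylsilyl)oxy]methyl}hexa-1,5-dien-1-yl]-5-oxooxolan-3-yl]carbonyl}-1,3-oxazolidin-2-one, via syn-aldol adduct 10 (not isolated)
Conditions: Bu2BOTf, iPr2NEt, CH2Cl2, −78 → 0 °C; then 6, −78 → 0 °C; pH 7 buffer, MeOH, H2O2, 0 °C; then PPTS (cat.), CH2Cl2, 25 °C
Reagents that add atoms: none
Why: Evans syn-aldol: only the imide is enolised to the Z-boron enolate, whose Zimmerman–Traxler transition state, shielded by the benzyl group, sets C6 (R) and C7 (S) in one event, and the new hydroxyl then closes the γ-lactone onto the methyl ester (5-exo-trig) to give the trans-lactone.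

Step 7
Reactants: 11 trans-γ-lactone imide
Product: 12 (4R,5R)-5-[(1E)-2-{[(tert-butyldiphenylsilyl)oxy]methyl}hexa-1,5-dien-1-yl]-4-(hydroxymethyl)oxolan-2-one
Conditions: NaBH4, THF–H2O (4:1), 0 → 25 °C
Reagents that add atoms: none
Why: Reductive removal of the auxiliary: NaBH4 in wet THF should reduce the activated imide carbonyl to the C8 primary alcohol faster than the γ-lactone and release 7 for reuse (the C7 descriptor changes only through CIP priorities).

Step 8
Reactants: 12 (4R,5R)-5-[(1E)-2-{[(tert-butyldiphenylsilyl)oxy]methyl}hexa-1,5-dien-1-yl]-4-(hydroxymethyl)oxolan-2-one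
Product: 13 (4R,5R)-5-[(1E)-2-{[(tert-butyldiphenylsilyl)oxy]methyl}hexa-1,5-dien-1-yl]-4-{[(triethylsilyl)oxy]methyl}oxolan-2-one
Conditions: Et3SiCl, imidazole, CH2Cl2, 0 °C
Reagents that add atoms: chlorotriethylsilane CC[Si](Cl)(CC)CC
Why: Silylation of the primary alcohol prevents alkoxide-induced translactonisation during the enolate step that follows.

Step 9
Reactants: 13 (4R,5R)-5-[(1E)-2-{[(tert-butyldiphenylsilyl)oxy]methyl}hexa-1,5-dien-1-yl]-4-{[(triethylsilyl)oxy]methyl}oxolan-2-one
Product: 14 (3R,4R,5R)-5-[(1E)-2-{[(tert-butyldiphenylsilyl)oxy]methyl}hexa-1,5-dien-1-yl]-3-[(dimethylamino)methyl]-4-{[(triethylsilyl)oxy]methyl}oxolan-2-one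
Conditions: LiN(SiMe3)2 (1.2 equiv), THF, −78 °C; then Eschenmoser's salt, −78 → 0 °C
Reagents that add atoms: N,N-dimethylmethyleneiminium iodide C=[N+](C)C.[I-]
Why: Mannich aminomethylation of the kinetic lactone enolate, anti to the C7 substituent, should give the 11βH amine, which carries C13 and masks the α-methylene group (the C11 configuration is inconsequential).

Step 10
Reactants: 14 Mannich base lactone; 15 methyl 2-(hydroxymethyl)prop-2-enoate
Product: 16 methyl (2E,6E)-6-{[(tert-butyldiphenylsilyl)oxy]methyl}-7-[(2R,3R,4R)-4-[(dimethylamino)methyl]-5-oxo-3-{[(triethylsilyl)oxy]methyl}oxolan-2-yl]-2-(hydroxymethyl)hepta-2,6-dienoate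
Conditions: 15 (5 equiv), TsOH·H2O (1.0 equiv), second-generation Hoveyda–Grubbs catalyst RuCl2(H2IMes)(=CH–C6H4-2-OiPr) (10 mol %), CH2Cl2, 40 °C; aq. NaHCO3
Reagents that add atoms: none
Why: Olefin cross-metathesis of the monosubstituted alkene with the 1,1-disubstituted acrylate installs C9, C10 and C14 in one step, with the amine protected as its tosylate salt and the trisubstituted C4=C5 alkene inert; mainly the E isomer is expected, but this geometry is erased in step 13.

Step 11
Reactants: 16 cross-metathesis product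
Product: 17 methyl (2E,6E)-6-{[(tert-butyldiphenylsilyl)oxy]methyl}-7-[(2R,3R,4R)-4-[(dimethylamino)methyl]-3-(hydroxymethyl)-5-oxooxolan-2-yl]-2-(hydroxymethyl)hepta-2,6-dienoate
Conditions: AcOH–THF–H2O (3:1:1), 25 °C
Reagents that add atoms: none
Why: Mild acid hydrolysis should cleave the primary triethylsilyl ether while the tert-butyldiphenylsilyl ether, the esters and the lactone survive.

Step 12
Reactants: 17 diol
Product: 18 methyl (2E,6E)-6-{[(tert-butyldiphenylsilyl)oxy]methyl}-7-[(2R,3S,4R)-4-[(dimethylamino)methyl]-3-formyl-5-oxooxolan-2-yl]-2-formylhepta-2,6-dienoate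
Conditions: Dess–Martin periodinane (3 equiv), NaHCO3, CH2Cl2, 0 → 25 °C; used crude at once
Reagents that add atoms: none
Why: Dess–Martin oxidation should convert both primary alcohols into the aliphatic C8 aldehyde and the 2-formyl enoate under near-neutral conditions; the all-trans lactone substitution is the thermodynamic arrangement at C7.

Step 13
Reactants: 18 dialdehyde
Product: 20 methyl 13-(dimethylamino)-8β-hydroxy-9α-[(triethylsilyl)oxy]-15-[(tert-butyldiphenylsilyl)oxy]-11βH-11,13-dihydrogermacra-1(10),4-dien-6α,12-olid-14-oate, via γ-siloxyallylchromium 19 (not isolated)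
Conditions: CrCl2 (8 equiv), Et3SiCl (2.5 equiv), THF, 25 °C, syringe-pump addition of 18 (final 0.003 M); aq. NaHCO3
Reagents that add atoms: chlorotriethylsilane CC[Si](Cl)(CC)CC
Why: Proposed new method: CrCl2 with Et3SiCl should reduce only the doubly activated 2-formyl enoate (the aliphatic C8 aldehyde is inert to divalent chromium) to an O-silylated allyl radical that a second CrCl2 captures as the trivalent γ-siloxyallylchromium 19, which adds through its oxygen-bearing terminus C9 to the tethered C8 aldehyde; the closest known reactions are the CrCl2/R3SiCl cross-pinacol-type coupling of enals with aldehydes and Nozaki–Hiyama allylation macrocyclisations. The ten-membered carbocycle closes in the 10-exo-trig mode at the aldehyde with allylic transposition (SE2′) through a chair six-membered Cr–O bridged transition state. The six-carbon C2–C7 tether is best spanned by the chair in which the C2 chain is pseudoaxial on C1 and C7 is equatorial on C8 (this also avoids A(1,2) strain with the ester on C10), which sets the new C1=C10 bond with C2 and C9 cis as in the target and erases the E/Z composition of 18. C9 is controlled by the enol ether geometry: with the siloxy group syn to C1 and anti to the ester, the preferred geometry of a 2-substituted 3-siloxyacrylate, this chair gives the 8,9-threo pair (9S). C8 is controlled by the 7S centre through Felkin–Anh attack anti to the C7–C11 bond with the tether carbon C6 inside, which gives 8S. The step needs γ- over α-attack (ten- rather than eight-membered ring) and differentiated O8/O9: the first should be secured by chromium residing on C1 so that bonding occurs at the siloxy terminus, the second because O9 leaves as its Et3Si ether while O8 leaves as a chromium alkoxide that is hydrolysed on work-up.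

Step 14
Reactants: 20 macrocyclic 8β-alcohol; 21 angelic acid [(2Z)-2-methylbut-2-enoic acid]
Product: 22 methyl 8β-angeloyloxy-13-(dimethylamino)-9α-[(triethylsilyl)oxy]-15-[(tert-butyldiphenylsilyl)oxy]-11βH-11,13-dihydrogermacra-1(10),4-dien-6α,12-olid-14-oate
Conditions: 21, 2,4,6-Cl3C6H2COCl, Et3N, PhMe, 25 °C; then 20, 80 °C
Reagents that add atoms: none
Why: Yamaguchi-type acylation with the preformed mixed anhydride should esterify the free C8 hydroxyl without isomerising the angeloyl unit to the tiglate; O9 is blocked as its silyl ether.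

Step 15
Reactants: 22 angelate
Product: 23 methyl 8β-angeloyloxy-13-(dimethylamino)-9α-hydroxy-15-[(tert-butyldiphenylsilyl)oxy]-11βH-11,13-dihydrogermacra-1(10),4-dien-6α,12-olid-14-oate
Conditions: HF·pyridine, pyridine, THF, 0 °C
Reagents that add atoms: none
Why: Buffered HF·pyridine should remove the secondary triethylsilyl ether much faster than the primary tert-butyldiphenylsilyl ether, and the acidic medium disfavours acyl migration.

Step 16
Reactants: 23 9α-alcohol
Product: 24 methyl 9α-acetoxy-8β-angeloyloxy-13-(dimethylamino)-15-[(tert-butyldiphenylsilyl)oxy]-11βH-11,13-dihydrogermacra-1(10),4-dien-6α,12-olid-14-oate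
Conditions: Ac2O, pyridine, DMAP (cat.), CH2Cl2, 0 → 25 °C
Reagents that add atoms: acetic anhydride CC(=O)OC(C)=O
Why: DMAP-catalysed acetylation of the allylic C9 alcohol, the only free hydroxyl.

Step 17
Reactants: 24 acetate
Product: 25 methyl 9α-acetoxy-8β-angeloyloxy-13-(dimethylamino)-15-hydroxy-11βH-11,13-dihydrogermacra-1(10),4-dien-6α,12-olid-14-oate
Conditions: HF·pyridine (excess), THF, 25 °C
Reagents that add atoms: none
Why: Fluoride cleavage of the remaining silyl ether should free the C15 alcohol without touching the three esters or the lactone.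

Step 18
Reactants: 25 Mannich base of the target
Product: 27 CNP0216801.4 methyl 9α-acetoxy-8β-angeloyloxy-15-hydroxygermacra-1(10)E,4E,11(13)-trien-6α,12-olid-14-oate (6R,7S,8S,9S), via trimethylammonium iodide 26 (not isolated)
Conditions: MeI, THF, 25 °C; then aq. NaHCO3, EtOAc, 25 °C
Reagents that add atoms: none
Why: N-Methylation followed by mild-base E1cB elimination of trimethylamine (retro-Mannich-type unmasking of an amine-protected α-methylene lactone) should reveal the C11=C13 methylene under conditions that spare the acetate, the angelate and the methyl ester.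

**Compound list**

1 | but-2-yne-1,4-diol | OCC#CCO | starting material
2 | 4-[(tert-butyldiphenylsilyl)oxy]but-2-yn-1-ol | OCC#CCO[Si](c1ccccc1)(c1ccccc1)C(C)(C)C | intermediate
3 | (2Z)-4-[(tert-butyldiphenylsilyl)oxy]-3-iodobut-2-en-1-ol | OC/C=C(/CO[Si](c1ccccc1)(c1ccccc1)C(C)(C)C)I | intermediate
4 | but-3-en-1-ylzinc bromide | C=CCC[Zn]Br | starting material
5 | (2E)-3-{[(tert-butyldiphenylsilyl)oxy]methyl}hepta-2,6-dien-1-ol | OC/C=C(/CO[Si](c1ccccc1)(c1ccccc1)C(C)(C)C)CCC=C | intermediate
6 | (2E)-3-{[(tert-butyldiphenylsilyl)oxy]methyl}hepta-2,6-dienal | O=C/C=C(/CO[Si](c1ccccc1)(c1ccccc1)C(C)(C)C)CCC=C | intermediate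
7 | (4S)-4-benzyl-1,3-oxazolidin-2-one | O=C1OC[C@H](Cc2ccccc2)N1 | starting material
8 | methyl 4-chloro-4-oxobutanoate | COC(=O)CCC(Cl)=O | starting material
9 | methyl 4-[(4S)-4-benzyl-2-oxo-1,3-oxazolidin-3-yl]-4-oxobutanoate | COC(=O)CCC(=O)N1[C@@H](Cc2ccccc2)COC1=O | intermediate
10 | syn-aldol adduct, methyl (3S,4R,5E)-3-{[(4S)-4-benzyl-2-oxo-1,3-oxazolidin-3-yl]carbonyl}-6-{[(tert-butyldiphenylsilyl)oxy]methyl}-4-hydroxydeca-5,9-dienoate | O[C@H](/C=C(/CO[Si](c1ccccc1)(c1ccccc1)C(C)(C)C)CCC=C)[C@H](CC(=O)OC)C(=O)N1[C@@H](Cc2ccccc2)COC1=O | intermediate (not isolated)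
11 | (4S)-4-benzyl-3-{[(2R,3S)-2-[(1E)-2-{[(tert-butyldiphenylsilyl)oxy]methyl}hexa-1,5-dien-1-yl]-5-oxooxolan-3-yl]carbonyl}-1,3-oxazolidin-2-one | C1C(=O)O[C@H](/C=C(/CO[Si](c2ccccc2)(c3ccccc3)C(C)(C)C)CCC=C)[C@H]1C(=O)N4[C@@H](Cc5ccccc5)COC4=O | intermediate
12 | (4R,5R)-5-[(1E)-2-{[(tert-butyldiphenylsilyl)oxy]methyl}hexa-1,5-dien-1-yl]-4-(hydroxymethyl)oxolan-2-one | C1C(=O)O[C@H](/C=C(/CO[Si](c2ccccc2)(c3ccccc3)C(C)(C)C)CCC=C)[C@H]1CO | intermediate
13 | (4R,5R)-5-[(1E)-2-{[(tert-butyldiphenylsilyl)oxy]methyl}hexa-1,5-dien-1-yl]-4-{[(triethylsilyl)oxy]methyl}oxolan-2-one | C1C(=O)O[C@H](/C=C(/CO[Si](c2ccccc2)(c3ccccc3)C(C)(C)C)CCC=C)[C@H]1CO[Si](CC)(CC)CC | intermediate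
14 | (3R,4R,5R)-5-[(1E)-2-{[(tert-butyldiphenylsilyl)oxy]methyl}hexa-1,5-dien-1-yl]-3-[(dimethylamino)methyl]-4-{[(triethylsilyl)oxy]methyl}oxolan-2-one | CN(C)C[C@@H]1C(=O)O[C@H](/C=C(/CO[Si](c2ccccc2)(c3ccccc3)C(C)(C)C)CCC=C)[C@H]1CO[Si](CC)(CC)CC | intermediate
15 | methyl 2-(hydroxymethyl)prop-2-enoate | C=C(CO)C(=O)OC | starting material
16 | methyl (2E,6E)-6-{[(tert-butyldiphenylsilyl)oxy]methyl}-7-[(2R,3R,4R)-4-[(dimethylamino)methyl]-5-oxo-3-{[(triethylsilyl)oxy]methyl}oxolan-2-yl]-2-(hydroxymethyl)hepta-2,6-dienoate | CN(C)C[C@@H]1C(=O)O[C@H](/C=C(/CO[Si](c2ccccc2)(c3ccccc3)C(C)(C)C)CC/C=C(/C(=O)OC)CO)[C@H]1CO[Si](CC)(CC)CC | intermediate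
17 | methyl (2E,6E)-6-{[(tert-butyldiphenylsilyl)oxy]methyl}-7-[(2R,3R,4R)-4-[(dimethylamino)methyl]-3-(hydroxymethyl)-5-oxooxolan-2-yl]-2-(hydroxymethyl)hepta-2,6-dienoate | CN(C)C[C@@H]1C(=O)O[C@H](/C=C(/CO[Si](c2ccccc2)(c3ccccc3)C(C)(C)C)CC/C=C(/C(=O)OC)CO)[C@H]1CO | intermediate
18 | methyl (2E,6E)-6-{[(tert-butyldiphenylsilyl)oxy]methyl}-7-[(2R,3S,4R)-4-[(dimethylamino)methyl]-3-formyl-5-oxooxolan-2-yl]-2-formylhepta-2,6-dienoate | CN(C)C[C@@H]1C(=O)O[C@H](/C=C(/CO[Si](c2ccccc2)(c3ccccc3)C(C)(C)C)CC/C=C(/C(=O)OC)C=O)[C@H]1C=O | intermediate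
19 | γ-siloxyallylchromium dichloride derived from 18 (Cr on C1, C1 epimers interconverting; Et3SiO on C9 syn to C1) | CN(C)C[C@@H]1C(=O)O[C@H](/C=C(/CO[Si](c2ccccc2)(c3ccccc3)C(C)(C)C)CCC([Cr](Cl)Cl)/C(C(=O)OC)=C\O[Si](CC)(CC)CC)[C@H]1C=O | intermediate (not isolated)
20 | methyl 13-(dimethylamino)-8β-hydroxy-9α-[(triethylsilyl)oxy]-15-[(tert-butyldiphenylsilyl)oxy]-11βH-11,13-dihydrogermacra-1(10),4-dien-6α,12-olid-14-oate | CN(C)C[C@@H]1C(=O)O[C@@H]2/C=C(/CO[Si](c3ccccc3)(c4ccccc4)C(C)(C)C)CC/C=C(/C(=O)OC)[C@H](O[Si](CC)(CC)CC)[C@@H](O)[C@@H]12 | intermediate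
21 | angelic acid, (2Z)-2-methylbut-2-enoic acid | C/C=C(/C)C(=O)O | starting material
22 | methyl 8β-angeloyloxy-13-(dimethylamino)-9α-[(triethylsilyl)oxy]-15-[(tert-butyldiphenylsilyl)oxy]-11βH-11,13-dihydrogermacra-1(10),4-dien-6α,12-olid-14-oate | CN(C)C[C@@H]1C(=O)O[C@@H]2/C=C(/CO[Si](c3ccccc3)(c4ccccc4)C(C)(C)C)CC/C=C(/C(=O)OC)[C@H](O[Si](CC)(CC)CC)[C@@H](OC(=O)/C(C)=C\C)[C@@H]12 | intermediate
23 | methyl 8β-angeloyloxy-13-(dimethylamino)-9α-hydroxy-15-[(tert-butyldiphenylsilyl)oxy]-11βH-11,13-dihydrogermacra-1(10),4-dien-6α,12-olid-14-oate | CN(C)C[C@@H]1C(=O)O[C@@H]2/C=C(/CO[Si](c3ccccc3)(c4ccccc4)C(C)(C)C)CC/C=C(/C(=O)OC)[C@H](O)[C@@H](OC(=O)/C(C)=C\C)[C@@H]12 | intermediate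
24 | methyl 9α-acetoxy-8β-angeloyloxy-13-(dimethylamino)-15-[(tert-butyldiphenylsilyl)oxy]-11βH-11,13-dihydrogermacra-1(10),4-dien-6α,12-olid-14-oate | CN(C)C[C@@H]1C(=O)O[C@@H]2/C=C(/CO[Si](c3ccccc3)(c4ccccc4)C(C)(C)C)CC/C=C(/C(=O)OC)[C@H](OC(C)=O)[C@@H](OC(=O)/C(C)=C\C)[C@@H]12 | intermediate
25 | methyl 9α-acetoxy-8β-angeloyloxy-13-(dimethylamino)-15-hydroxy-11βH-11,13-dihydrogermacra-1(10),4-dien-6α,12-olid-14-oate | CN(C)C[C@@H]1C(=O)O[C@@H]2/C=C(/CO)CC/C=C(/C(=O)OC)[C@H](OC(C)=O)[C@@H](OC(=O)/C(C)=C\C)[C@@H]12 | intermediate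
26 | N-methyl quaternary ammonium iodide of 25 (13-trimethylammonio) | C[N+](C)(C)C[C@@H]1C(=O)O[C@@H]2/C=C(/CO)CC/C=C(/C(=O)OC)[C@H](OC(C)=O)[C@@H](OC(=O)/C(C)=C\C)[C@@H]12.[I-] | intermediate (not isolated)
27 | CNP0216801.4, methyl 9α-acetoxy-8β-angeloyloxy-15-hydroxygermacra-1(10)E,4E,11(13)-trien-6α,12-olid-14-oate (6R,7S,8S,9S) | C=C1C(=O)O[C@@H]2/C=C(/CO)CC/C=C(/C(=O)OC)[C@H](OC(C)=O)[C@@H](OC(=O)/C(C)=C\C)[C@@H]12 | target

**Step count**

Total steps: 18. Longest linear sequence: 17 steps (steps 1–4 and 6–18; step 5 is a one-step branch).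

**Steps most likely to fail**

1. Step 13 (Proposed new method). What may go wrong: loss of stereocontrol at C9 through reaction of the enol ether geometry with the siloxy group anti to C1; closure through C1 to an eight-membered ring; or plain reduction and oligomerisation of the 2-formyl enoate. Fallback, setting out from 18: a McMurry-type pinacol coupling with low-valent titanium (TiCl3(DME)1.5, zinc–copper couple, DME, 25 °C, slow addition) is a known way to close medium rings between two aldehyde carbons and is expected to favour the trans (threo) diol in a ten-membered ring. It would give the 8β,9α-diol macrocycle F1. Selective silylation of the less hindered allylic C9 hydroxyl (Et3SiCl 1.0 equiv, imidazole, CH2Cl2, −40 °C) would then come back to the route at 20.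

2. Step 10. What may go wrong: deactivation of the ruthenium catalyst by the basic amine and sluggish cross-metathesis of the 1,1-disubstituted acrylate, with competing homodimerisation of the terminal alkene. Fallback, setting out from 13 (no amine present yet): cross-metathesis with 15 under the same catalyst would give the hydroxy enoate lactone F2. Aminomethylation of its lactone enolate (LiN(SiMe3)2 2.2 equiv, THF, −78 °C; Eschenmoser's salt; the transient N,O-acetal on O9 is lost on aqueous work-up) would come back to the route at 16. The order of metathesis and amine introduction is thereby reversed.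

3. Step 14. What may go wrong: slow acylation of the hindered C8 hydroxyl accompanied by Z-to-E isomerisation of the angeloyl unit and partial retro-Mannich loss of dimethylamine at 80 °C. Fallback, setting out from 20: esterification of O8 with 2-[bis(2,2,2-trifluoroethoxy)phosphoryl]propanoic acid (EDC·HCl, DMAP, CH2Cl2, 25 °C) would give the 8-O-phosphonopropionate F3. A Z-selective Still–Gennari olefination with acetaldehyde (KN(SiMe3)2, 18-crown-6, THF, −78 °C) would build the angelate in place and come back to the route at 22.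

**Further compounds**

F1 | step 13 | methyl 13-(dimethylamino)-8β,9α-dihydroxy-15-[(tert-butyldiphenylsilyl)oxy]-11βH-11,13-dihydrogermacra-1(10),4-dien-6α,12-olid-14-oate (8β,9α-diol macrocycle) | CN(C)C[C@@H]1C(=O)O[C@@H]2/C=C(/CO[Si](c3ccccc3)(c4ccccc4)C(C)(C)C)CC/C=C(/C(=O)OC)[C@H](O)[C@@H](O)[C@@H]12
F2 | step 10 | methyl (2E,6E)-6-{[(tert-butyldiphenylsilyl)oxy]methyl}-2-(hydroxymethyl)-7-[(2R,3R)-5-oxo-3-{[(triethylsilyl)oxy]methyl}oxolan-2-yl]hepta-2,6-dienoate (hydroxy enoate lactone) | C1C(=O)O[C@H](/C=C(/CO[Si](c2ccccc2)(c3ccccc3)C(C)(C)C)CC/C=C(/C(=O)OC)CO)[C@H]1CO[Si](CC)(CC)CC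
F3 | step 14 | 8-O-{2-[bis(2,2,2-trifluoroethoxy)phosphoryl]propanoyl} derivative of 20 (8-O-phosphonopropionate; epimeric at the phosphonate α-carbon, a centre destroyed in the olefination) | CN(C)C[C@@H]1C(=O)O[C@@H]2/C=C(/CO[Si](c3ccccc3)(c4ccccc4)C(C)(C)C)CC/C=C(/C(=O)OC)[C@H](O[Si](CC)(CC)CC)[C@@H](OC(=O)C(C)P(=O)(OCC(F)(F)F)OCC(F)(F)F)[C@@H]12
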